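The target stops short of what the partner charge allows: in the grey run it levels near 17.0 % of the starting material, which is 0.0748 M against 0.0912 M of partner, with most of the starting material still present.

| setting | blue | grey | ochre | Wednesday's | Monday's | Tuesday's | Saturday's | Thursday's |
|---|---|---|---|---|---|---|---|---|
| starting material | 0.11 M | 0.44 M | 0.096 M | 0.096 M | 0.15 M | 0.30 M | 0.096 M | 0.096 M |
| partner | 0.0912 M | 0.0912 M | 0.0912 M | 0.200 M | 0.0912 M | 0.150 M | 0.0912 M | 0.0912 M |
| second substrate | 0.048 M | 0.048 M | 0.075 M | 0.200 M | 0.0250 M | 0.0480 M | 0.0480 M | 0.0150 M |
| catalyst | 11 mM | 11 mM | 11 mM | 3.0 mM | 4.0 mM | 11 mM | 11 mM | 40 mM |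
| remark | run made earlier | run made earlier | run made earlier |  |  |  |  |  |
| time |  |  |  | 10 min | 10 min | 10 min | 10 min | 10 min |

| run | time / min | target / % | starting material / % |
|---|---|---|---|
| blue | 0.500 | 17.8 | 81.4 |
| blue | 1.00 | 28.0 | 71.4 |
| blue | 2.00 | 37.5 | 61.4 |
| blue | 4.00 | 45.0 | 53.9 |
| blue | 8.00 | 48.3 | 50.5 |
| grey | 0.500 | 12.8 | 86.7 |
| grey | 1.00 | 15.9 | 84.0 |
| grey | 2.00 | 16.8 | 83.3 |
| grey | 4.00 | 17.0 | 83.0 |
| grey | 8.00 | 16.5 | 83.1 |
| ochre | 0.500 | 17.7 | 82.0 |
| ochre | 1.00 | 26.0 | 73.1 |
| ochre | 2.00 | 34.0 | 65.3 |
| ochre | 4.00 | 38.8 | 60.6 |
| ochre | 8.00 | 41.0 | 58.7 |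

(standard deviation of a reading: 0.3 percentage points)

- the numbers in the tables scatter by 0.3 percentage points (one standard deviation)
- no earlier run changes the charge of catalyst; that part of a forecast is a guess

1. the flasks by amount of target, in percent of the starting material charged, highest first, at 10 min (Wednesday's / Monday's / Tuesday's / Saturday's / Thursday's)
2. the amount of target, in percent of the starting material charged of the flask you put first, at 10 min
3. the amount of target, in percent of the starting material charged of the flask you put last, at 10 min

The reckoning here assumes that the second substrate competes for the partner. Each route is taken to use one partner and to run in proportion to its own substrate, so the shared catalyst cancels from the ratio of rates. If the partner charge of 0.0912 M has been used by 8.00 min, the ochre run then reads 2.21 for the selectivity factor s, the logarithm of the fraction of second substrate left divided by that of the fraction of starting material left. The blue run's last reading, on the same assumption, gives 2.31.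

If x is the fraction of starting material left, the second substrate keeps x^s, and the end comes when the two amounts used add up to the partner charge. In this reckoning the catalyst cancels from the end state and enters through how fast that end is approached. Solved by substitution, this gives a conversion of 79.9 % for Thursday's and 39.4 % for Tuesday's, both taken as finished. Wednesday's and Monday's hold 3.0 mM and 4.0 mM of catalyst, less than the 11 mM of the earlier runs, so whether they finish by 10 min is a guess, and so is their place in the order.

The forecast differs: Thursday's > Saturday's > Tuesday's > Monday's > Wednesday's, with 88 % and 13.5 %. It reads the plateaus thus: “They look like catalyst death”.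

The flasks give Thursday's > Saturday's > Wednesday's > Monday's > Tuesday's, with 79.3 % and 38.8 %.

    starting material + partner + catalyst → catalyst + target (k = 8.80 M⁻² s⁻¹)
    second substrate + partner + catalyst → catalyst + second product (k = 19.0 M⁻² s⁻¹)
    starting material + partner → uncatalysed product (k = 0.00170 M⁻¹ s⁻¹)

In Tuesday's, half of the target's turnover was done by 0.355 min, and 97 % of the second product's stood by 2.00 min. At 10.0 min in Tuesday's the partner stood at 0 % of its charge and the catalyst at 100 % of its charge, and the conversion was 39.5 %, beside the reckoned 39.4 %. The 60.5 % of starting material left in Tuesday's, raised to s, gives 32.9 %, and the second substrate stood at 34.4 % of its charge.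

Tuesday's flask with 0.18 M of starting material reckons to a conversion of 60.0 %. That flask gives 59.2 % of target.

The data come from a simulation with made-up constants; the scatter is artificial.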